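**Retrosynthetic overview**

1. Pharbinilic acid 18 comes from the protected benzofuran 16 (7-allyl ester, ethyl furan-ester, 13-acetate); deprotection is last and the furan is the last ring formed.
2. The furan of 16 comes from salicylaldehyde 10 and ethyl diazoacetate 11: intermolecular aldol-type C–C bond formation, 1,2-aryl shift, lactol closure, dehydration.
3. Aldehyde 10 comes from phenol 7 by ortho-formylation at the only free ortho position (C2).
4. The aromatic ring A (phenol 5) comes from enone-lactone 3 by decarboxylative aromatisation; 3 comes from gibberellic acid by esterification and allylic oxidation.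
5. Rings B, C and D with C6, C8, C9 and C13 are taken unchanged from gibberellic acid; ring order: B/C/D given, ring A aromatised, furan annulated.

Assumption: gibberellic acid (GA3, a bulk fermentation product) counts as a cheap commercial starting material and supplies all four stereocentres; gibberellane numbering is used (ring A = C1–C5 and C10, C7 = carboxyl on C6, C13 = bridgehead carbinol, C16=C17 = exocyclic methylene).

**Route**

Step 1
Reactants: 1 gibberellic acid (GA3)
Product: 2 allyl gibberellate (GA3 7-allyl ester)
Conditions: allyl bromide, KHCO3, DMF, rt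
Reagents that add atoms: allyl bromide, C=CCBr
Why: SN2 O-alkylation of the carboxylate under bicarbonate, which is too weak a base to isomerise the allylic lactone or alkylate the alcohols; the allyl ester is chosen because it can later be removed under neutral conditions, and no stereocentre is touched.

Step 2
Reactants: 2 allyl gibberellate
Product: 3 allyl 3-oxogibberellate (ring A 1-en-3-one, 19,10-lactone intact)
Conditions: activated MnO2 (excess), CH2Cl2, rt
Reagents that add atoms: none
Why: chemoselective allylic alcohol oxidation by MnO2 converts the secondary allylic 3-OH into the enone while the tertiary 13-OH and both isolated alkenes are inert; only the C3 centre is removed.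

Step 3
Reactants: 3 allyl 3-oxogibberellate
Product: 5 allyl 3-hydroxyallogibberate (ring A phenol with 13-OH free), via dienone acid 4 (not isolated)
Conditions: 1 M HCl, THF/H2O (1:1), 65 °C
Reagents that add atoms: none
Why: acid-promoted decarboxylative aromatisation, in which alkyl–oxygen ionisation of the tertiary allylic lactone and loss of H5 give the linear dienone β-keto acid 4, whose decarboxylation gives the dienol, i.e. the phenol; these are the conditions that convert GA3 into allogibberic acid, under which C6, C8, C9, C13 and the 13-hydroxy-16-ene unit survive, while C4, C5 and C10 lose their stereochemistry by design.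

Step 4
Reactants: 5 allyl 3-hydroxyallogibberate
Product: 6 allyl 3,13-di-O-acetyl-3-hydroxyallogibberate
Conditions: Ac2O, Et3N, DMAP, CH2Cl2, rt to 35 °C
Reagents that add atoms: acetic anhydride, CC(=O)OC(C)=O
Why: DMAP-catalysed acylation esterifies the phenol and the tertiary bridgehead alcohol; the 13-acetate blocks the acid-induced pinacol-type Wagner–Meerwein rearrangement of rings C and D and any O–H insertion in the later diazo step.

Step 5
Reactants: 6 allyl 3,13-di-O-acetyl-3-hydroxyallogibberate
Product: 7 allyl 13-O-acetyl-3-hydroxyallogibberate (free phenol)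
Conditions: pyrrolidine (1.5 equiv), CH2Cl2, 0 °C to rt
Reagents that add atoms: none
Why: chemoselective aminolysis, because the aryl acetate (phenoxide leaving group) reacts far faster than the hindered tertiary acetate or the hindered allyl ester.

Step 6
Reactants: 7 allyl 13-O-acetyl-3-hydroxyallogibberate; 8 paraformaldehyde
Product: 10 allyl 13-O-acetyl-2-formyl-3-hydroxyallogibberate (salicylaldehyde), via hydroxymethylphenol 9 (not isolated)
Conditions: MgCl2, Et3N, MeCN, reflux
Reagents that add atoms: none
Why: magnesium-phenoxide-directed ortho-formylation (Casnati–Skattebøl) delivers formaldehyde to C2, the only free ortho position (the other carries the methyl, para is substituted), and a second formaldehyde oxidises the hydroxymethyl phenoxide 9 by Oppenauer-type hydride transfer.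

Step 7
Reactants: 10 salicylaldehyde; 11 ethyl diazoacetate
Product: 14 lactol (ethyl 2-hydroxy-2,3-dihydrobenzofuran-3-carboxylate fused at C2–C3 of ring A; diastereomer mixture), via diazonium aldol adduct 12 (not isolated), via formyl ester 13 (not isolated)
Conditions: HBF4·OEt2 (10 mol %), slow addition of 11 (1.6 equiv), CH2Cl2, rt
Reagents that add atoms: none
Why: acid-catalysed aldol-type addition of the nucleophilic diazo carbon to the aldehyde joins the two fragments, the electron-rich aryl group then migrates 1,2 with loss of N2 (Roskamp-type homologation) so that the arene ends up on the ester-bearing carbon, and the ortho OH traps the new aldehyde as lactol; the two new lactol centres are uncontrolled and are removed in step 8.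

Step 8
Reactants: 14 lactol
Product: 16 13-O-acetylpharbinilic acid 7-allyl ester ethyl ester (benzofuran diester), via lactol trifluoroacetate 15 (not isolated)
Conditions: TFAA, pyridine, CH2Cl2, 0 °C; then Et3N, rt
Reagents that add atoms: none
Why: acylation of the lactol OH followed by base-induced E1cB-type β-elimination (the C3–H is benzylic and α to the ester) is driven by aromatisation to the furan and avoids the concentrated H2SO4 normally used for this dehydration, which the exocyclic alkene would not tolerate.

Step 9
Reactants: 16 benzofuran diester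
Product: 17 13-O-acetylpharbinilic acid ethyl ester (free C7 acid)
Conditions: Pd(PPh3)4 (5 mol %), morpholine, THF, rt
Reagents that add atoms: none
Why: Tsuji–Trost allyl transfer from the ester to morpholine by zerovalent palladium is neutral, so C6 is not epimerised; the ethyl ester is untouched and the 13-acetate, although allylic, is a bridgehead ester whose π-allyl complex would be anti-Bredt.

Step 10
Reactants: 17 13-O-acetylpharbinilic acid ethyl ester
Product: 18 pharbinilic acid
Conditions: LiOH (10 equiv), THF/MeOH/H2O, 40 °C; then 1 M HCl to pH 3 at 0 °C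
Reagents that add atoms: lithium hydroxide in water, [Li+].[OH-]
Why: saponification cleaves the ethyl benzofuran-3-carboxylate and the tertiary acetate while C7 is already a carboxylate, so the benzylic C6–H cannot be enolised and its configuration is kept; cold, brief acidification spares the 13-hydroxy-16-ene unit.

**Compound list**

1 | gibberellic acid (GA3) | C=C1C[C@]23C[C@@]1(O)CC[C@H]2[C@@]14C=C[C@H](O)[C@@](C)(C(=O)O1)[C@H]4[C@@H]3C(=O)O | starting material
2 | allyl gibberellate | C=C1C[C@]23C[C@@]1(O)CC[C@H]2[C@@]14C=C[C@H](O)[C@@](C)(C(=O)O1)[C@H]4[C@@H]3C(=O)OCC=C | intermediate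
3 | allyl 3-oxogibberellate (ring A enone, lactone intact) | C=C1C[C@]23C[C@@]1(O)CC[C@H]2[C@@]14C=CC(=O)[C@@](C)(C(=O)O1)[C@H]4[C@@H]3C(=O)OCC=C | intermediate
4 | ring A 1,5(10)-dien-3-one 4-carboxylic acid, 7-allyl ester (dienone acid) | C=C1C[C@]23C[C@@]1(O)CC[C@H]2C1=C([C@@H]3C(=O)OCC=C)[C@](C)(C(=O)O)C(=O)C=C1 | intermediate
5 | allyl 3-hydroxyallogibberate | C=C1C[C@]23C[C@@]1(O)CC[C@H]2c1ccc(O)c(C)c1[C@@H]3C(=O)OCC=C | intermediate
6 | allyl 3,13-di-O-acetyl-3-hydroxyallogibberate | C=C1C[C@]23C[C@@]1(OC(C)=O)CC[C@H]2c1ccc(OC(C)=O)c(C)c1[C@@H]3C(=O)OCC=C | intermediate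
7 | allyl 13-O-acetyl-3-hydroxyallogibberate | C=C1C[C@]23C[C@@]1(OC(C)=O)CC[C@H]2c1ccc(O)c(C)c1[C@@H]3C(=O)OCC=C | intermediate
8 | paraformaldehyde (formaldehyde polymer; monomer shown) | C=O | starting material
9 | allyl 13-O-acetyl-3-hydroxy-2-(hydroxymethyl)allogibberate | C=C1C[C@]23C[C@@]1(OC(C)=O)CC[C@H]2c1cc(CO)c(O)c(C)c1[C@@H]3C(=O)OCC=C | intermediate
10 | allyl 13-O-acetyl-2-formyl-3-hydroxyallogibberate | C=C1C[C@]23C[C@@]1(OC(C)=O)CC[C@H]2c1cc(C=O)c(O)c(C)c1[C@@H]3C(=O)OCC=C | intermediate
11 | ethyl diazoacetate | CCOC(=O)C=[N+]=[N-] | starting material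
12 | β-hydroxy-α-diazonium ester at C2 (tetrafluoroborate; new centres undefined) | C=C1C[C@]23C[C@@]1(OC(C)=O)CC[C@H]2c1cc(C(O)C([N+]#N)C(=O)OCC)c(O)c(C)c1[C@@H]3C(=O)OCC=C.F[B-](F)(F)F | intermediate
13 | ethyl 2-aryl-3-oxopropanoate at C2 (formyl ester; new centre undefined) | C=C1C[C@]23C[C@@]1(OC(C)=O)CC[C@H]2c1cc(C(C=O)C(=O)OCC)c(O)c(C)c1[C@@H]3C(=O)OCC=C | intermediate
14 | lactol: ethyl 2-hydroxy-2,3-dihydrobenzofuran-3-carboxylate fused to ring A (13-OAc, 7-allyl ester; lactol centres undefined) | C=C1C[C@]23C[C@@]1(OC(C)=O)CC[C@H]2c1cc2C(C(=O)OCC)C(O)Oc2c(C)c1[C@@H]3C(=O)OCC=C | intermediate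
15 | lactol trifluoroacetate | C=C1C[C@]23C[C@@]1(OC(C)=O)CC[C@H]2c1cc2C(C(=O)OCC)C(OC(=O)C(F)(F)F)Oc2c(C)c1[C@@H]3C(=O)OCC=C | intermediate
16 | 13-O-acetylpharbinilic acid 7-allyl ester ethyl ester | C=C1C[C@]23C[C@@]1(OC(C)=O)CC[C@H]2c1cc2c(C(=O)OCC)coc2c(C)c1[C@@H]3C(=O)OCC=C | intermediate
17 | 13-O-acetylpharbinilic acid ethyl ester (C7 acid free) | C=C1C[C@]23C[C@@]1(OC(C)=O)CC[C@H]2c1cc2c(C(=O)OCC)coc2c(C)c1[C@@H]3C(=O)O | intermediate
18 | pharbinilic acid | C=C1C[C@]23C[C@@]1(O)CC[C@H]2c1cc2c(C(=O)O)coc2c(C)c1[C@@H]3C(=O)O | target

**Totals and risks**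

Total step count: 10. Longest linear sequence: 10 steps (1 to 18).

Steps most likely to fail:

Step 3 (decarboxylative aromatisation). The enone may make lactone ionisation slow enough for ring C/D rearrangement or ester hydrolysis to compete. The fallback sets out from 3 and replaces ionisation by reduction and dehydrogenation. Zn dust in AcOH/THF at rt reductively cleaves the γ-acyloxy enone, and the freed β-keto acid decarboxylates on warming to 50 °C to give the ring A β,γ-enone allyl 13-hydroxy-3-oxo-19,20-dinorgibberella-1(10),16-dien-7-oate F1. One equivalent of DDQ in dioxane at rt, the aromatisation used for 19-nor steroid enones, then dehydrogenates F1 and the route is rejoined at 5.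

Step 7 (diazoacetate aldol and aryl shift). The strong acid catalyst may isomerise the exocyclic alkene, or hydride may migrate instead of aryl. The fallback sets out from 7 and forms the C–O bond first. I2 and morpholine in CH2Cl2 at 0 °C iodinate the only free ortho position to give allyl 13-O-acetyl-3-hydroxy-2-iodoallogibberate F2. DABCO-catalysed oxa-Michael addition of F2 to ethyl propiolate gives the (E)-β-aryloxyacrylate F3. A phosphine-free intramolecular Heck cyclisation (Pd(OAc)2, n-Bu4NCl, NaHCO3, DMF, 80 °C) closes the furan and comes back at 16; any allyl ester lost to zerovalent palladium only delivers 17 one step early. Steps 6 to 8 are bypassed.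

Step 8 (lactol dehydration). Under base the lactol can open to the formyl-ester enolate and be acylated in the open form. The fallback sets out from 14 and goes through an acetal. MeOH, PPTS and 3 Å sieves at rt give the 2-methoxy-2,3-dihydrobenzofuran methyl acetal F4. TMSOTf and i-Pr2NEt in CH2Cl2 at −20 to 0 °C (acetal-to-enol-ether elimination through the ring oxocarbenium ion) then expel the methoxy group and come back at 16.

**Further compounds**

F1 | step 3 | allyl 13-hydroxy-3-oxo-19,20-dinorgibberella-1(10),16-dien-7-oate (C4 epimer mixture) | C=C1C[C@]23C[C@@]1(O)CC[C@H]2C1=CCC(=O)C(C)[C@H]1[C@@H]3C(=O)OCC=C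
F2 | step 7 | allyl 13-O-acetyl-3-hydroxy-2-iodoallogibberate | C=C1C[C@]23C[C@@]1(OC(C)=O)CC[C@H]2c1cc(I)c(O)c(C)c1[C@@H]3C(=O)OCC=C
F3 | step 7 | ethyl (E)-3-aryloxyacrylate of F2 (aryl ether at the C3 oxygen) | C=C1C[C@]23C[C@@]1(OC(C)=O)CC[C@H]2c1cc(I)c(O/C=C/C(=O)OCC)c(C)c1[C@@H]3C(=O)OCC=C
F4 | step 8 | methyl acetal of lactol 14 (ethyl 2-methoxy-2,3-dihydrobenzofuran-3-carboxylate) | C=C1C[C@]23C[C@@]1(OC(C)=O)CC[C@H]2c1cc2C(C(=O)OCC)C(OC)Oc2c(C)c1[C@@H]3C(=O)OCC=C
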